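**Retrosynthetic overview**

1. The target is a 4-alkylcatechol: benzene ring a1–a6, the 5-oxoicosyl chain on a1, hydroxyls on a3 and a4. Because the a4 oxygen is para to the chain, the ring maps onto a 4-alkylcyclohex-2-enone (C=O = a4, chain-bearing CH = a1, enone α-carbon = a3); a3 is oxygenated through the epoxide and the ring is dehydrogenated last.
2. The carbocycle, the only ring made, is cut at a1–a6 (Michael addition of an aldehyde enamine to methyl vinyl ketone) and at a2=a3 (aldol condensation).
3. The aldehyde partner, a 7-oxo aldehyde with its ketone masked as a dioxolane, comes from palmitoyl chloride and 7-bromohept-1-ene by Weinreb ketone synthesis, ketalisation and ozonolysis.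
4. Endgame: alkaline epoxidation, acid isomerisation to the diosphenol with loss of the ketal, then dehydrogenation over Pd/C.

Key step: step 5

Remark: the target has no stereocentre. The ring stereocentres of 12–17 arise as racemates or diastereomer mixtures, are all destroyed in step 8, and are therefore drawn without configuration.

**Route**

Step 1
Reactants: 1 hexadecanoyl chloride (palmitoyl chloride)
Product: 2 N-methoxy-N-methylhexadecanamide
Conditions: MeNHOMe·HCl, K2CO3, CH2Cl2–H2O, 0 °C → rt
Reagents that add atoms: N,O-dimethylhydroxylamine hydrochloride, CNOC.Cl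
Why: Schotten–Baumann N-acylation, in which the hydroxylamine freed by carbonate attacks the acid chloride in the organic phase much faster than water does, should give the Weinreb amide cleanly.

Step 2
Reactants: 2 N-methoxy-N-methylhexadecanamide; 3 7-bromohept-1-ene
Product: 6 tricos-1-en-8-one, via hept-6-enylmagnesium bromide 4 (not isolated), via chelated tetrahedral bromomagnesium adduct 5 (not isolated)
Conditions: 3, Mg, I2 (cat.), THF, rt → 45 °C; then 2, THF, 0 °C → rt; then 1 M HCl (aq), 0 °C
Reagents that add atoms: none
Why: Weinreb ketone synthesis, in which Grignard reagent 4 adds once to 2 to give the five-membered magnesium chelate 5 that does not collapse until the acidic quench, so the ketone is released only when no nucleophile remains and the remote terminal alkene is untouched.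

Step 3
Reactants: 6 tricos-1-en-8-one
Product: 7 2-(hept-6-en-1-yl)-2-pentadecyl-1,3-dioxolane
Conditions: HOCH2CH2OH, p-TsOH·H2O (cat.), PhMe, reflux, Dean–Stark
Reagents that add atoms: ethylene glycol, OCCO
Why: Acid-catalysed ketalisation (1,3-dioxolane formation) is driven to completion by azeotropic removal of water, and the isolated terminal alkene should not migrate under catalytic sulfonic acid.

Step 4
Reactants: 7 2-(hept-6-en-1-yl)-2-pentadecyl-1,3-dioxolane
Product: 9 6-(2-pentadecyl-1,3-dioxolan-2-yl)hexanal, via ozonide 8 (not isolated)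
Conditions: O3, NaHCO3, CH2Cl2, −78 °C; then PPh3, −78 °C → rt
Reagents that add atoms: ozone, [O-][O+]=O
Why: Ozonolysis with reductive work-up (Criegee mechanism) gives ozonide 8 by cycloaddition, cycloreversion and recombination and PPh3 reduces it to the aldehyde, while the dioxolane should survive because its ketal carbon carries no hydrogen for ozone to attack and the medium is buffered.

Step 5
Reactants: 9 6-(2-pentadecyl-1,3-dioxolan-2-yl)hexanal; 10 methyl vinyl ketone (but-3-en-2-one)
Product: 14 4-[4-(2-pentadecyl-1,3-dioxolan-2-yl)butyl]cyclohex-2-en-1-one (racemic), via pyrrolidine enamine 11 (not isolated), via keto aldehyde 12 (not isolated), via aldol 13 (not isolated)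
Conditions: pyrrolidine (1.05 equiv), 4 Å MS, PhMe, rt; then 10 (slow addition), 0 °C → rt; then H2O, rt; then KOH (aq), n-Bu4NOH (cat.), THF–Et2O, reflux
Reagents that add atoms: none
Why: Pyrrolidine condenses only with the aldehyde of 9 to give enamine 11, whose β-carbon (the future a1) adds to the terminal carbon of 10 in a Stork enamine Michael addition (bond a1–a6), and water then releases the 1,5-keto aldehyde 12. Hydroxide generates the methyl ketone enolate, which attacks the aldehyde carbon in a 6-(enolendo)-exo-trig aldol closure to 13, and E1cB dehydration gives the conjugated enone 14 (bond a2=a3). The closest known reaction type is the Stork enamine addition of aldehyde enamines to methyl vinyl ketone followed by intramolecular aldol condensation (a Robinson-type annulation) to 4-substituted cyclohex-2-enones. The new stereocentre at C4 and the transient carbinol carbon of 13 are formed without control, which is acceptable because both are erased on aromatisation. The step needs chemoselective enamine formation, mono-addition and a single aldol regiochemistry: the dioxolane keeps the C7 ketone out of enamine and aldol chemistry, one equivalent of 10 added slowly meets an enamine that becomes less nucleophilic once it is more substituted, and the only strain-free closure joins the ketone methyl to the aldehyde carbon. The ketal is stable to the amine and hydroxide used throughout.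

Step 6
Reactants: 14 4-[4-(2-pentadecyl-1,3-dioxolan-2-yl)butyl]cyclohex-2-en-1-one
Product: 15 5-[4-(2-pentadecyl-1,3-dioxolan-2-yl)butyl]-7-oxabicyclo[4.1.0]heptan-2-one (the 2,3-epoxy ketone; diastereomer mixture)
Conditions: 30% H2O2 (aq), NaOH (cat.), MeOH–THF, 0 °C
Reagents that add atoms: hydrogen peroxide, OO
Why: Weitz–Scheffer nucleophilic epoxidation, in which hydroperoxide anion adds to the β-carbon (a2) and the enolate closes onto oxygen, should attack mainly anti to the C4 chain to give the trans epoxide (substrate control, of no consequence since both epoxide carbons become sp2 later) and leaves the dioxolane intact in the basic medium.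

Step 7
Reactants: 15 5-[4-(2-pentadecyl-1,3-dioxolan-2-yl)butyl]-7-oxabicyclo[4.1.0]heptan-2-one
Product: 17 2-hydroxy-4-(5-oxoicosyl)cyclohex-2-en-1-one (diosphenol; racemic), via ketal diosphenol 16 (not isolated)
Conditions: H2SO4 (cat.), AcOH, rt; then H2O, 40 °C
Reagents that add atoms: water, O
Why: Acid-catalysed epoxy ketone to diosphenol isomerisation, the usual route from 2,3-epoxycyclohexanones to 2-hydroxycyclohex-2-enones, opens the protonated epoxide at the β-carbon with acetic acid and eliminates acetic acid through the enol so that oxygen remains on a3, after which the added water hydrolyses the dioxolane under the same acid.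

Step 8
Reactants: 17 2-hydroxy-4-(5-oxoicosyl)cyclohex-2-en-1-one
Product: 18 1-(3,4-dihydroxyphenyl)icosan-5-one (target)
Conditions: 10% Pd/C, mesitylene, reflux, Ar sweep
Reagents that add atoms: none
Why: Catalytic dehydrogenative aromatisation over palladium on carbon, a known conversion of cyclohexane-1,2-diones and their enols into catechols, requires the loss of only one molecule of H2, is driven by aromatisation and removal of the gas, and should leave the saturated dialkyl ketone untouched under neutral conditions.

**Compound list**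

1 | hexadecanoyl chloride | CCCCCCCCCCCCCCCC(=O)Cl | starting material
2 | N-methoxy-N-methylhexadecanamide | CCCCCCCCCCCCCCCC(=O)N(C)OC | intermediate
3 | 7-bromohept-1-ene | C=CCCCCCBr | starting material
4 | hept-6-enylmagnesium bromide | C=CCCCCC[Mg]Br | intermediate
5 | bromomagnesium 8-[methoxy(methyl)amino]tricos-1-en-8-olate (chelated tetrahedral adduct) | CCCCCCCCCCCCCCCC(CCCCCC=C)(O[Mg]Br)N(C)OC | intermediate
6 | tricos-1-en-8-one | C=CCCCCCC(=O)CCCCCCCCCCCCCCC | intermediate
7 | 2-(hept-6-en-1-yl)-2-pentadecyl-1,3-dioxolane | C=CCCCCCC1(CCCCCCCCCCCCCCC)OCCO1 | intermediate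
8 | 2-pentadecyl-2-[5-(1,2,4-trioxolan-3-yl)pentyl]-1,3-dioxolane (ozonide) | C1OOC(CCCCCC2(CCCCCCCCCCCCCCC)OCCO2)O1 | intermediate
9 | 6-(2-pentadecyl-1,3-dioxolan-2-yl)hexanal | O=CCCCCCC1(CCCCCCCCCCCCCCC)OCCO1 | intermediate
10 | methyl vinyl ketone (but-3-en-2-one) | CC(=O)C=C | starting material
11 | 1-[(1E)-6-(2-pentadecyl-1,3-dioxolan-2-yl)hex-1-en-1-yl]pyrrolidine | N1(CCCC1)/C=C/CCCCC2(CCCCCCCCCCCCCCC)OCCO2 | intermediate
12 | 5-oxo-2-[4-(2-pentadecyl-1,3-dioxolan-2-yl)butyl]hexanal (racemic) | CC(=O)CCC(C=O)CCCCC1(CCCCCCCCCCCCCCC)OCCO1 | intermediate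
13 | 3-hydroxy-4-[4-(2-pentadecyl-1,3-dioxolan-2-yl)butyl]cyclohexan-1-one (diastereomer mixture) | O=C1CCC(CCCCC2(CCCCCCCCCCCCCCC)OCCO2)C(O)C1 | intermediate
14 | 4-[4-(2-pentadecyl-1,3-dioxolan-2-yl)butyl]cyclohex-2-en-1-one (racemic) | O=C1C=CC(CCCCC2(CCCCCCCCCCCCCCC)OCCO2)CC1 | intermediate
15 | 5-[4-(2-pentadecyl-1,3-dioxolan-2-yl)butyl]-7-oxabicyclo[4.1.0]heptan-2-one (diastereomer mixture) | O=C1CCC(CCCCC2(CCCCCCCCCCCCCCC)OCCO2)C3OC13 | intermediate
16 | 2-hydroxy-4-[4-(2-pentadecyl-1,3-dioxolan-2-yl)butyl]cyclohex-2-en-1-one (racemic) | O=C1CCC(CCCCC2(CCCCCCCCCCCCCCC)OCCO2)C=C1O | intermediate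
17 | 2-hydroxy-4-(5-oxoicosyl)cyclohex-2-en-1-one (racemic) | O=C1CCC(CCCCC(=O)CCCCCCCCCCCCCCC)C=C1O | intermediate
18 | 1-(3,4-dihydroxyphenyl)icosan-5-one | CCCCCCCCCCCCCCCC(=O)CCCCc1ccc(O)c(O)c1 | target

**Step count**

Total steps: 8. Longest linear sequence: 8 steps (1 → 18); 3 and 10 enter as purchased materials.

**Steps most likely to fail**

Step 5. The enamine regenerated after the first conjugate addition still carries an α-hydrogen and may add a second molecule of 10, and 10 may oligomerise under amine catalysis, so mono-annulation could be inefficient. The fallback sets out from 9 and comes back at 12, replacing the conjugate addition by a C-alkylation and a later oxidation. Aldehyde 9 is condensed with tert-butylamine (4 Å MS, CH2Cl2, rt) to N-tert-butyl-6-(2-pentadecyl-1,3-dioxolan-2-yl)hexan-1-imine F1. Deprotonation with LiN(i-Pr)2 (THF, −78 °C) and alkylation of the aza-enolate with 4-iodobut-1-ene should give, with the mono-selectivity typical of metalated imines, N-tert-butyl-2-(but-3-en-1-yl)-6-(2-pentadecyl-1,3-dioxolan-2-yl)hexan-1-imine F2. Two-phase hydrolysis with aqueous NaOAc–AcOH buffer (pH 4.5, Et2O, rt) frees 2-(but-3-en-1-yl)-6-(2-pentadecyl-1,3-dioxolan-2-yl)hexanal F3 without touching the ketal. Tsuji–Wacker oxidation (PdCl2 cat., CuCl, O2, DMF–H2O, rt) turns the terminal alkene into the methyl ketone, which is 12, and 12 is closed with KOH and n-Bu4NOH as in the last stage of step 5 to 14.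

Step 7. On protonation the epoxide may open with acyl or hydride migration (ring contraction to a formylcyclopentanone), or the acetoxy ketol may fail to eliminate, so the diosphenol is not reached cleanly. The fallback sets out from 14 and comes back at 18; it oxygenates a5, which is equivalent to a3 in the catechol by the a1–a4 axis. Kinetic deprotonation of 14 at C6 with NaN(SiMe3)2 (THF, −78 °C) and hydroxylation of the cross-conjugated enolate with 2-(phenylsulfonyl)-3-phenyloxaziridine should give 6-hydroxy-4-[4-(2-pentadecyl-1,3-dioxolan-2-yl)butyl]cyclohex-2-en-1-one F4. Dess–Martin periodinane (NaHCO3, CH2Cl2, 0 °C) oxidises the ketol to 5-[4-(2-pentadecyl-1,3-dioxolan-2-yl)butyl]cyclohex-3-ene-1,2-dione F5. F5 is already at the oxidation level of the arene and should tautomerise on brief treatment with Et3N to 4-[4-(2-pentadecyl-1,3-dioxolan-2-yl)butyl]benzene-1,2-diol F6; a wash with aqueous Na2S2O4 returns any o-quinone. Hydrolysis with 1 M HCl in THF at rt under argon then gives 18.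

Step 8. Hydrogen released on the catalyst may be transferred to unreacted substrate (disproportionation), or the chelating 1,2-dioxygenated ring may adsorb strongly on palladium and stall the aromatisation. The fallback sets out from 14 and comes back at 18; it reverses the order, aromatising first and introducing the second oxygen afterwards. The dioxolane of 14 is hydrolysed (1 M HCl, THF, rt) to 4-(5-oxoicosyl)cyclohex-2-en-1-one F7. Homogeneous aerobic dehydrogenation (Pd(O2CCF3)2 cat., 2-(dimethylamino)pyridine cat., p-TsOH cat., O2 1 atm, DMSO, 80 °C) should give 1-(4-hydroxyphenyl)icosan-5-one F8, the cross-conjugated dienone tautomerising as it forms. Ortho-oxygenation of the phenol with 2-iodoxybenzoic acid (DMF, rt) gives 4-(5-oxoicosyl)cyclohexa-3,5-diene-1,2-dione F9, which is reduced in the same flask with aqueous Na2S2O4 to 18.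

**Further compounds**

F1 | step 5 | N-tert-butyl-6-(2-pentadecyl-1,3-dioxolan-2-yl)hexan-1-imine | CC(C)(C)/N=C/CCCCCC1(CCCCCCCCCCCCCCC)OCCO1
F2 | step 5 | N-tert-butyl-2-(but-3-en-1-yl)-6-(2-pentadecyl-1,3-dioxolan-2-yl)hexan-1-imine (racemic) | CC(C)(C)/N=C/C(CCC=C)CCCCC1(CCCCCCCCCCCCCCC)OCCO1
F3 | step 5 | 2-(but-3-en-1-yl)-6-(2-pentadecyl-1,3-dioxolan-2-yl)hexanal (racemic) | O=CC(CCC=C)CCCCC1(CCCCCCCCCCCCCCC)OCCO1
F4 | step 7 | 6-hydroxy-4-[4-(2-pentadecyl-1,3-dioxolan-2-yl)butyl]cyclohex-2-en-1-one (diastereomer mixture) | O=C1C=CC(CCCCC2(CCCCCCCCCCCCCCC)OCCO2)CC1O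
F5 | step 7 | 5-[4-(2-pentadecyl-1,3-dioxolan-2-yl)butyl]cyclohex-3-ene-1,2-dione (racemic) | O=C1C=CC(CCCCC2(CCCCCCCCCCCCCCC)OCCO2)CC1=O
F6 | step 7 | 4-[4-(2-pentadecyl-1,3-dioxolan-2-yl)butyl]benzene-1,2-diol | Oc1ccc(CCCCC2(CCCCCCCCCCCCCCC)OCCO2)cc1O
F7 | step 8 | 4-(5-oxoicosyl)cyclohex-2-en-1-one (racemic) | O=C1C=CC(CCCCC(=O)CCCCCCCCCCCCCCC)CC1
F8 | step 8 | 1-(4-hydroxyphenyl)icosan-5-one | CCCCCCCCCCCCCCCC(=O)CCCCc1ccc(O)cc1
F9 | step 8 | 4-(5-oxoicosyl)cyclohexa-3,5-diene-1,2-dione | CCCCCCCCCCCCCCCC(=O)CCCCC1=CC(=O)C(=O)C=C1
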